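Ring A is built last rather than bought. Its C5 methoxy and C7 hydroxy groups sit on the four-carbon arc C5–C8 that spans the C4a=C8a bond shared with pyranone ring C. This is the oxygen pattern of a 1,1-dimethoxy-3-silyloxybutadiene. Cutting C4a–C5 and C8–C8a therefore leads back to that diene and to a monocyclic 4-pyranone that bears the MOM-protected chromenyl ring B on one alpha-carbon and bromine on the other. One operation forms both bonds, closes ring A and aromatises it by expelling HBr, MeOH and the silyl group, so the 5-OMe/7-OH pair arrives already differentiated. Everything else is routine cross-coupling and chromene chemistry.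

Key step: step 10

Remark: the target has no stereocentre. The ring-fusion carbons of the transient cycloadduct are the only stereocentres met on the way; they form racemic and vanish on aromatisation.

Step 1
Reactants: 1 benzene-1,2-diol (catechol)
Product: 2 2-(methoxymethoxy)phenol
Conditions: 1 (2 equiv), MOMCl (1 equiv), iPr2NEt, CH2Cl2, 0 °C → rt, under argon
Reagents that add atoms: chloromethyl methyl ether (MOMCl), COCCl
Why: Williamson-type O-alkylation of a symmetrical diphenol, run with the cheap, water-extractable diol in excess to suppress double protection; masking one oxygen first also keeps a free ortho-phenol away from the later alkyne chemistry.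

Step 2
Reactants: 2 2-(methoxymethoxy)phenol
Product: 3 4-bromo-2-(methoxymethoxy)phenol
Conditions: NBS (1.0 equiv), MeCN, 0 °C
Reagents that add atoms: N-bromosuccinimide, O=C1CCC(=O)N1Br
Why: Near-neutral electrophilic aromatic bromination in which the free hydroxyl outranks the acetal oxygen as director and places bromine para to itself, at the future chromene C6, before any alkene is present to compete.

Step 3
Reactants: 3 4-bromo-2-(methoxymethoxy)phenol, 4 3-chloro-3-methylbut-1-yne
Product: 5 4-bromo-2-(methoxymethoxy)-1-[(2-methylbut-3-yn-2-yl)oxy]benzene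
Conditions: 4 (1.3 equiv), DBU, CuCl2·2H2O (1 mol %), MeCN, 0 °C → rt
Reagents that add atoms: none
Why: Copper-catalysed O-propargylation of a phenol with a tertiary propargylic chloride, the standard entry to aryl 1,1-dimethylpropargyl ethers, which tolerates aryl bromides and acetals.

Step 4
Reactants: 5 4-bromo-2-(methoxymethoxy)-1-[(2-methylbut-3-yn-2-yl)oxy]benzene
Product: 8 6-bromo-8-(methoxymethoxy)-2,2-dimethyl-2H-chromene, via ortho-allenylphenol 6 (not isolated), via ortho-quinone methide 7 (not isolated)
Conditions: N,N-diethylaniline, 180 °C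
Reagents that add atoms: none
Why: Aromatic propargyl Claisen rearrangement cascade ([3,3] shift with rearomatisation to 6, 1,5-hydrogen shift to 7, oxa-6π electrocyclisation) that can end only at the single free ortho carbon, while the basic solvent protects the MOM group from adventitious acid.

Step 5
Reactants: 8 6-bromo-8-(methoxymethoxy)-2,2-dimethyl-2H-chromene
Product: 9 2-[8-(methoxymethoxy)-2,2-dimethyl-2H-chromen-6-yl]-4,4,5,5-tetramethyl-1,3,2-dioxaborolane
Conditions: B2pin2 (1.1 equiv), Pd(dppf)Cl2 (3 mol %), KOAc, 1,4-dioxane, 85 °C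
Reagents that add atoms: bis(pinacolato)diboron, CC1(C)OB(OC1(C)C)B1OC(C)(C)C(C)(C)O1
Why: Miyaura borylation of an aryl bromide, an acetate-buffered palladium process that leaves the hindered chromene alkene and the MOM ether untouched and fixes boron at C6 without relying on C–H selectivity.

Step 6
Reactants: 10 4H-pyran-4-one
Product: 11 3,5-dibromo-4H-pyran-4-one
Conditions: Br2 (2.2 equiv), pyridine (2.5 equiv), CH2Cl2, 0 °C → rt
Reagents that add atoms: bromine, BrBr
Why: Electrophilic alpha-bromination of a vinylogous ester (attack of C3 and then C5 on bromine, oxocarbenium ion, proton loss to pyridine), with the two cross-conjugated enol-ether halves reacting in turn.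

Step 7
Reactants: 9 2-[8-(methoxymethoxy)-2,2-dimethyl-2H-chromen-6-yl]-4,4,5,5-tetramethyl-1,3,2-dioxaborolane, 11 3,5-dibromo-4H-pyran-4-one
Product: 12 3-bromo-5-[8-(methoxymethoxy)-2,2-dimethyl-2H-chromen-6-yl]-4H-pyran-4-one
Conditions: 11 (3 equiv, excess recovered), Pd(PPh3)4 (5 mol %), Na2CO3, DME–H2O, 60 °C
Reagents that add atoms: none
Why: Suzuki–Miyaura coupling as practised on 3-halochromones, with the symmetrical dibromide in excess so that single arylation prevails and with carbonate at moderate temperature to spare the base-sensitive pyranone.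

Step 8
Reactants: 13 1,1-dimethoxyethene
Product: 14 4,4-dimethoxybut-3-en-2-one
Conditions: AcCl (1 equiv), 13 (2.1 equiv), Et2O, 0 °C → reflux
Reagents that add atoms: acetyl chloride, CC(=O)Cl
Why: C-acylation of a ketene acetal by an acid chloride, with the second equivalent of 13 serving as the HCl scavenger so that no amine base, which would generate ketene, is needed.

Step 9
Reactants: 14 4,4-dimethoxybut-3-en-2-one
Product: 15 [(4,4-dimethoxybuta-1,3-dien-2-yl)oxy]trimethylsilane
Conditions: TMSCl, Et3N, ZnCl2 (cat.), toluene, 40 °C; filtration and distillation under dry conditions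
Reagents that add atoms: chlorotrimethylsilane, C[Si](C)(C)Cl
Why: Soft enolisation and O-silylation of a methyl ketone whose only enolisable position is the methyl group, which gives the cross-conjugated 2-silyloxydiene.

Step 10
Reactants: 12 3-bromo-5-[8-(methoxymethoxy)-2,2-dimethyl-2H-chromen-6-yl]-4H-pyran-4-one, 15 [(4,4-dimethoxybuta-1,3-dien-2-yl)oxy]trimethylsilane
Product: 20 7-hydroxy-5-methoxy-3-[8-(methoxymethoxy)-2,2-dimethyl-2H-chromen-6-yl]-4H-chromen-4-one, via silyloxypyrylium triflate 16 (not isolated), via cis-fused bromo ketal cycloadduct 17 (not isolated), via bromo cyclohexadiene 18 (not isolated), via 7-O-trimethylsilyl isoflavone 19 (not isolated)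
Conditions: TMSOTf (1.2 equiv), 2,6-di-tert-butyl-4-methylpyridine (0.2 equiv), CH2Cl2, 0 °C; 15 (2.5 equiv), −78 → 0 °C; Et3N (5 equiv), 0 °C → rt; then aq citric acid–MeOH, rt
Reagents that add atoms: none
Why: Proposed new method: TMSOTf silylates the pyranone carbonyl to the 4-silyloxypyrylium salt 16, the CH2 terminus of 15 attacks its C2 (the oxygen-bearing carbon next to C3–Br, future C8a), and the resulting bromo enol silane carbon C3 (future C4a) closes on the dimethoxy-substituted terminus (future C5), releasing TMSOTf and giving 17 by a polar, asynchronous [4+2]. Ring A is thereby closed by intermolecular [4+2] annulation across C2=C3 of ring C, the second bond being a 6-(enolexo)-endo-trig conjugate closure if the two bonds form in sequence. TMSOTf/Et3N then removes one C5 methoxy group and a C8 proton (a vinylogous ketal-to-enol-ether elimination) to give diene 18, which loses HBr across C4a–C8a even though H and Br are cis because the step is now an aromatisation, and the aryl silyl ether 19 is hydrolysed on work-up. The closest known reaction types are additions of 1,1-dialkoxy-3-silyloxybutadienes to haloquinones with loss of hydrogen halide and alcohol, silyl-triflate-triggered conjugate addition/ring closure of 2-silyloxydienes on chromones via 4-silyloxybenzopyrylium salts, and Diels–Alder/dehydrobromination of 2-bromocycloalkenones; none has been shown on a monocyclic 3-bromo-4-pyranone. The step needs orientation (the nucleophilic CH2 terminus pairs with the oxygen-bearing beta-carbon, which puts OMe on C5 next to C4=O), site selectivity for C2=C3(Br) over C5(aryl)=C6 (bromine activates C2 inductively, the twisted aryl group shields C6, and only the bromo adduct has an exit to an arene) and chemoselectivity (the chromene C3=C4 bond is a donor-substituted styrene with no low-lying acceptor orbital for a nucleophilic diene; any MOM loss here would only anticipate step 11). The two stereocentres of 17 and 18 (C4a and C8a, cis by suprafacial addition) are erased on aromatisation, so no permanent stereocentre has to be controlled.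

Step 11
Reactants: 20 7-hydroxy-5-methoxy-3-[8-(methoxymethoxy)-2,2-dimethyl-2H-chromen-6-yl]-4H-chromen-4-one
Product: 21 7-hydroxy-3-(8-hydroxy-2,2-dimethyl-2H-chromen-6-yl)-5-methoxy-4H-chromen-4-one (glycyrrhizaisoflavone B)
Conditions: conc. HCl (cat.), MeOH, 45 °C
Reagents that add atoms: none
Why: Acid-catalysed acetal exchange cleaves the aryl MOM ether under conditions too mild to touch the C5 methyl ether, the pyranone or the 2,2-dimethylchromene.

Compound list
1 | benzene-1,2-diol (catechol) | Oc1ccccc1O | starting material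
2 | 2-(methoxymethoxy)phenol | COCOc1ccccc1O | intermediate
3 | 4-bromo-2-(methoxymethoxy)phenol | COCOc1cc(Br)ccc1O | intermediate
4 | 3-chloro-3-methylbut-1-yne | CC(C)(Cl)C#C | starting material
5 | 4-bromo-2-(methoxymethoxy)-1-[(2-methylbut-3-yn-2-yl)oxy]benzene | C#CC(C)(C)Oc1ccc(Br)cc1OCOC | intermediate
6 | 4-bromo-2-(methoxymethoxy)-6-(3-methylbuta-1,2-dien-1-yl)phenol | CC(C)=C=Cc1cc(Br)cc(OCOC)c1O | intermediate
7 | (6Z)-4-bromo-2-(methoxymethoxy)-6-(3-methylbut-2-en-1-ylidene)cyclohexa-2,4-dien-1-one | CC(C)=C/C=C1/C=C(Br)C=C(OCOC)C1=O | intermediate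
8 | 6-bromo-8-(methoxymethoxy)-2,2-dimethyl-2H-chromene | COCOc1cc(Br)cc2C=CC(C)(C)Oc12 | intermediate
9 | 2-[8-(methoxymethoxy)-2,2-dimethyl-2H-chromen-6-yl]-4,4,5,5-tetramethyl-1,3,2-dioxaborolane | COCOc1cc(B2OC(C)(C)C(C)(C)O2)cc2C=CC(C)(C)Oc12 | intermediate
10 | 4H-pyran-4-one | O=c1ccocc1 | starting material
11 | 3,5-dibromo-4H-pyran-4-one | O=c1c(Br)cocc1Br | intermediate
12 | 3-bromo-5-[8-(methoxymethoxy)-2,2-dimethyl-2H-chromen-6-yl]-4H-pyran-4-one | O=c1c(Br)cocc1-c1cc(OCOC)c2OC(C)(C)C=Cc2c1 | intermediate
13 | 1,1-dimethoxyethene | C=C(OC)OC | starting material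
14 | 4,4-dimethoxybut-3-en-2-one | CC(=O)C=C(OC)OC | intermediate
15 | [(4,4-dimethoxybuta-1,3-dien-2-yl)oxy]trimethylsilane | COC(OC)=CC(=C)O[Si](C)(C)C | intermediate
16 | 3-bromo-5-[8-(methoxymethoxy)-2,2-dimethyl-2H-chromen-6-yl]-4-[(trimethylsilyl)oxy]pyrylium trifluoromethanesulfonate | C[Si](C)(C)Oc1c(Br)c[o+]cc1-c1cc(OCOC)c2OC(C)(C)C=Cc2c1.[O-]S(=O)(=O)C(F)(F)F | intermediate
17 | cis-4a-bromo-5,5-dimethoxy-3-[8-(methoxymethoxy)-2,2-dimethyl-2H-chromen-6-yl]-7-[(trimethylsilyl)oxy]-4a,5,8,8a-tetrahydro-4H-chromen-4-one (H-8a and Br-4a on the same face; racemic, one enantiomer drawn) | COC1(OC)C=C(O[Si](C)(C)C)C[C@H]2OC=C(c3cc(OCOC)c4OC(C)(C)C=Cc4c3)C(=O)[C@@]12Br | intermediate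
18 | cis-4a-bromo-5-methoxy-3-[8-(methoxymethoxy)-2,2-dimethyl-2H-chromen-6-yl]-7-[(trimethylsilyl)oxy]-4a,8a-dihydro-4H-chromen-4-one (H-8a and Br-4a on the same face; racemic, one enantiomer drawn) | COC1=CC(O[Si](C)(C)C)=C[C@H]2OC=C(c3cc(OCOC)c4OC(C)(C)C=Cc4c3)C(=O)[C@@]12Br | intermediate
19 | 5-methoxy-3-[8-(methoxymethoxy)-2,2-dimethyl-2H-chromen-6-yl]-7-[(trimethylsilyl)oxy]-4H-chromen-4-one | COc1cc(O[Si](C)(C)C)cc2occ(-c3cc(OCOC)c4c(c3)C=CC(C)(C)O4)c(=O)c12 | intermediate
20 | 7-hydroxy-5-methoxy-3-[8-(methoxymethoxy)-2,2-dimethyl-2H-chromen-6-yl]-4H-chromen-4-one | COc1cc(O)cc2occ(-c3cc(OCOC)c4c(c3)C=CC(C)(C)O4)c(=O)c12 | intermediate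
21 | 7-hydroxy-3-(8-hydroxy-2,2-dimethyl-2H-chromen-6-yl)-5-methoxy-4H-chromen-4-one (glycyrrhizaisoflavone B) | COc1cc(O)cc2occ(-c3cc(O)c4c(c3)C=CC(C)(C)O4)c(=O)c12 | target

Total step count: 11. Longest linear sequence: 8 (steps 1, 2, 3, 4, 5, 7, 10, 11).

Steps most likely to fail

1. Step 10. Four failure processes are foreseeable:
   - The vinylogous-ester double bond may refuse the diene.
   - The diene may attack the pyrylium carbon next to the aryl group.
   - The sequence may stall after the first C–C bond and drain away through retro-oxa-Michael opening of ring C.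
   - Bromine may be lost reductively instead of as HBr.

   The fallback takes ring A from the aromatic pool and forms the C3–aryl bond last by known 3-iodochromone chemistry. It sets out from 9. Commercial 1-(2,4-dihydroxy-6-methoxyphenyl)ethan-1-one is protected with MOMCl/iPr2NEt at the non-chelated 4-hydroxyl to give 1-[2-hydroxy-6-methoxy-4-(methoxymethoxy)phenyl]ethan-1-one F1. Condensation with DMF dimethyl acetal gives (E)-3-(dimethylamino)-1-[2-hydroxy-6-methoxy-4-(methoxymethoxy)phenyl]prop-2-en-1-one F2. Iodine-induced cyclisation gives 3-iodo-5-methoxy-7-(methoxymethoxy)-4H-chromen-4-one F3. Suzuki–Miyaura coupling with 9 (Pd(PPh3)4, Na2CO3) gives 5-methoxy-7-(methoxymethoxy)-3-[8-(methoxymethoxy)-2,2-dimethyl-2H-chromen-6-yl]-4H-chromen-4-one F4. HCl in MeOH then removes both MOM groups, and the sequence comes back to the route at 21.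

2. Step 7. The statistical coupling may run on to double arylation, and aqueous base may open the bromopyranone ring. The fallback replaces statistics by halogen differentiation and sets out from 10. One equivalent of Br2 with pyridine gives 3-bromo-4H-pyran-4-one F5. Iodination of the remaining alpha-carbon with I2 and (NH4)2Ce(NO3)6 in MeCN gives 3-bromo-5-iodo-4H-pyran-4-one F6. Coupling with an equimolar amount of 9 near room temperature should then engage only the weaker C–I bond, and the sequence comes back at 12.

3. Step 2. Bromination may spread over the positions para to either oxygen or ortho to the hydroxyl, and traces of HBr may erode the acetal. The fallback drops electrophilic halogenation in favour of sterically governed C–H borylation and sets out from 2. Copper-catalysed propargylation with 4 gives 1-(methoxymethoxy)-2-[(2-methylbut-3-yn-2-yl)oxy]benzene F7. Thermal Claisen rearrangement gives 8-(methoxymethoxy)-2,2-dimethyl-2H-chromene F8. Borylation with B2pin2, [Ir(OMe)(cod)]2 and 4,4'-di-tert-butyl-2,2'-bipyridine at the only arene C–H without an ortho neighbour (C6) then comes back at 9.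

Further compounds
F1 | step 10 | 1-[2-hydroxy-6-methoxy-4-(methoxymethoxy)phenyl]ethan-1-one | CC(=O)c1c(O)cc(OCOC)cc1OC
F2 | step 10 | (E)-3-(dimethylamino)-1-[2-hydroxy-6-methoxy-4-(methoxymethoxy)phenyl]prop-2-en-1-one | CN(C)/C=C/C(=O)c1c(O)cc(OCOC)cc1OC
F3 | step 10 | 3-iodo-5-methoxy-7-(methoxymethoxy)-4H-chromen-4-one | COc1cc(OCOC)cc2occ(I)c(=O)c12
F4 | step 10 | 5-methoxy-7-(methoxymethoxy)-3-[8-(methoxymethoxy)-2,2-dimethyl-2H-chromen-6-yl]-4H-chromen-4-one | COc1cc(OCOC)cc2occ(-c3cc(OCOC)c4c(c3)C=CC(C)(C)O4)c(=O)c12
F5 | step 7 | 3-bromo-4H-pyran-4-one | O=c1ccocc1Br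
F6 | step 7 | 3-bromo-5-iodo-4H-pyran-4-one | O=c1c(Br)cocc1I
F7 | step 2 | 1-(methoxymethoxy)-2-[(2-methylbut-3-yn-2-yl)oxy]benzene | C#CC(C)(C)Oc1ccccc1OCOC
F8 | step 2 | 8-(methoxymethoxy)-2,2-dimethyl-2H-chromene | COCOc1cccc2C=CC(C)(C)Oc12
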